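Rings B and C are each cut into a four-carbon 3-ethoxycyclobutenone and a two-carbon siloxyalkyne. In both rings C2, C4 and C6 carry oxygen, while C1, C3 and C5 carry the central CH2, the outer CH2 and the propionyl group. This strict alternation, with the central CH2 on the cyclobutenone sp3 carbon, lets one twofold thermal benzannulation of a CH2-linked bis(cyclobutenone) close rings B and C, each with three differentiated oxygens and one free C–H. The outer-bridge carbon enters on the alkyne as CH2NEt2, so rings A and D are attached afterwards by amine loss and conjugate addition, without any oxidation beside the diarylmethane CH2.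

Key step: step 3

Remarks on the chemistry
- Atom map, checked against the target and found consistent: cyclobutenone C4 becomes arene C1 (central CH2), the carbonyl carbon C2 (free OH), the alkyne carbons C3 (outer-bridge carbon) and C4 (OSi), cyclobutenone C2–H becomes C5 (propionyl site), and cyclobutenone C3 becomes C6 (OEt).
- Design change: a C3 methyl group could not be oxidised selectively next to the doubly benzylic central CH2, and a benzylic ether or ester there would not survive Lewis-acid acylation; C3 therefore carries CH2NEt2 from the alkyne onwards (inert as its AlCl3 or BBr3 complex, a leaving group only on heating). The carbon skeleton of the benzannulation product and the bonds formed are unchanged.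
- Assumption: ethoxyacetylene (solution in hexanes), N,N-diethylprop-2-yn-1-amine and flopropione (2,4,6-trihydroxypropiophenone) are taken as commercial.
- The target has no stereocentre; 6 is used as its mixture of meso and racemic diastereomers, and both centres vanish in step 3.

Step 1
Reactants: 1 glutaryl dichloride; 2 ethoxyacetylene
Product: 6 4,4'-methylenebis(3-ethoxycyclobut-2-en-1-one), via ketene acid chloride 3 (not isolated), via cyclobutenone acid chloride 4 (not isolated), via cyclobutenone ketene 5 (not isolated)
Conditions: 2 (5 equiv), Et3N (2.5 equiv), Et2O, 1 added over 8 h, 0 °C → rt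
Reagents that add atoms: none
Why: Triethylamine dehydrochlorinates each acyl chloride end to an alkylketene, which undergoes the regioselective ketene–ynol ether [2+2] cycloaddition (ketene carbonyl carbon to the unsubstituted alkyne carbon), while slow addition into excess alkyne should keep the half-reacted ketene from cyclising onto its own acyl chloride; the two sp3 centres form unselectively, which is harmless because step 3 destroys them.

Step 2
Reactants: 7 N,N-diethylprop-2-yn-1-amine
Product: 10 N,N-diethyl-3-(triisopropylsilyloxy)prop-2-yn-1-amine, via lithium acetylide 8 (not isolated), via lithium ynolate 9 (not isolated)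
Conditions: n-BuLi, THF, −78 °C; t-BuOOH, LiN(SiMe3)2, −78 → 0 °C; i-Pr3SiOTf, −78 °C → rt
Reagents that add atoms: tert-butyl hydroperoxide, CC(C)(C)OO; triisopropylsilyl trifluoromethanesulfonate, CC(C)[Si](OS(=O)(=O)C(F)(F)F)(C(C)C)C(C)C
Why: Oxidation of a lithium acetylide by lithium tert-butyl peroxide (electrophilic oxygen transfer to a carbanion) gives the ynolate, which the bulky silyl triflate traps on oxygen to give the siloxyalkyne; the tertiary amine is inert to both reagents at low temperature.

Step 3
Reactants: 6 4,4'-methylenebis(3-ethoxycyclobut-2-en-1-one); 10 N,N-diethyl-3-(triisopropylsilyloxy)prop-2-yn-1-amine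
Product: 15 bis[3-(diethylaminomethyl)-6-ethoxy-2-hydroxy-4-(triisopropylsilyloxy)phenyl]methane, via bis(vinylketene) 11 (not isolated), via twofold cyclobutenone adduct 12 (not isolated), via bis(dienylketene) 13 (not isolated), via bis(cyclohexadienone) 14 (not isolated)
Conditions: 10 (3 equiv), toluene (0.05 M), 90 °C, sealed tube, argon
Reagents that add atoms: none
Why: Each cyclobutenone opens by thermal conrotatory 4π electrocyclic cleavage of its C1–C4 bond to a (2-ethoxyvinyl)ketene, which adds the siloxyalkyne in a [2+2] cycloaddition; the resulting 4-vinylcyclobutenone opens again to a dienylketene that closes by 6π electrocyclisation and tautomerises to the phenol. The closest known reaction is the Danheiser benzannulation of cyclobutenones with siloxyalkynes, which gives resorcinol monosilyl ethers with the alkyne substituent between the two oxygens. Rings B and C are each closed by the 6π electrocyclisation that joins the ketene carbon to the carbon bearing the central CH2, after the [2+2] step has made the two new C–C bonds (aminomethyl-bearing alkyne carbon to the former carbonyl carbon, siloxy carbon to the former C2–H carbon). No stereocentre is created, and the two sp3 centres of 6 disappear in the first ring opening, so the diastereomer mixture converges. The step needs one regiochemistry of alkyne addition, secured by the polarisation of the ynol ether: its carbon remote from oxygen is the nucleophile that attacks the ketene carbonyl carbon, which places oxygen on alternate ring carbons. Excess alkyne and dilution are meant to keep ketene dimerisation and acylation of the new phenol behind the cycloaddition.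

Step 4
Reactants: 15 bis[3-(diethylaminomethyl)-6-ethoxy-2-hydroxy-4-(triisopropylsilyloxy)phenyl]methane
Product: 16 1,1'-{methylenebis[5-(diethylaminomethyl)-2-ethoxy-4-hydroxy-6-(triisopropylsilyloxy)-3,1-phenylene]}di(propan-1-one)
Conditions: AlCl3 (excess, premixed with 15), EtCOCl, CH2Cl2, −20 → 0 °C; aq. NaHCO3 work-up
Reagents that add atoms: propionyl chloride, CCC(Cl)=O
Why: Friedel–Crafts acylation at the only unsubstituted ring carbon, which is activated by two ortho oxygens and the para hydroxyl, while the amine is tied up as its AlCl3 complex and so can be neither acylated nor expelled.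

Step 5
Reactants: 16 1,1'-{methylenebis[5-(diethylaminomethyl)-2-ethoxy-4-hydroxy-6-(triisopropylsilyloxy)-3,1-phenylene]}di(propan-1-one)
Product: 17 1,1'-{methylenebis[5-(diethylaminomethyl)-2,4,6-trihydroxy-3,1-phenylene]}di(propan-1-one)
Conditions: BBr3, CH2Cl2, −78 → 0 °C; MeOH; then KF, MeOH, rt; work-up at pH 7
Reagents that add atoms: none
Why: Lewis-acid ether cleavage, in which BBr3 bound to the ethoxy oxygen (held by chelation to the neighbouring ketone) lets bromide remove the ethyl group by SN2, fluoride then strips the silyl ethers, and tertiary benzylic amines and the acyl-deactivated diarylmethane tolerate the reagent.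

Step 6
Reactants: 18 flopropione (1-(2,4,6-trihydroxyphenyl)propan-1-one)
Product: 19 3,5-dihydroxy-6,6-dimethyl-2-propanoylcyclohexa-2,4-dien-1-one (propionylfilicinic acid)
Conditions: MeI (2.2 equiv), NaOMe, MeOH, 0 °C → rt; aq. HCl
Reagents that add atoms: iodomethane, CI
Why: Dearomatising geminal C-methylation of an acylphloroglucinol polyanion, the established access to acylfilicinic acids, in which the second methyl group should enter mainly at the already methylated ring carbon.

Step 7
Reactants: 17 1,1'-{methylenebis[5-(diethylaminomethyl)-2,4,6-trihydroxy-3,1-phenylene]}di(propan-1-one); 19 3,5-dihydroxy-6,6-dimethyl-2-propanoylcyclohexa-2,4-dien-1-one (2.2 equiv)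
Product: 21 4,4'-{methylenebis[(2,4,6-trihydroxy-5-propanoyl-3,1-phenylene)methylene]}bis(3,5-dihydroxy-6,6-dimethyl-2-propanoylcyclohexa-2,4-dien-1-one) (target CNP0541376.0), via bis(o-quinone methide) 20 (not isolated)
Conditions: 1,4-dioxane, 90 °C, N2 stream; aq. HCl work-up
Reagents that add atoms: none
Why: Thermal elimination of diethylamine from each o-hydroxybenzylamine (Mannich base) gives an o-quinone methide that is captured by Michael addition of the enolic C4–H carbon of 19 and rearomatises (amine-exchange alkylation of a cyclic 1,3-dicarbonyl); rings B and C have no free carbon left, so self-condensation is excluded.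

Compound list
1 | glutaryl dichloride | O=C(Cl)CCCC(Cl)=O | starting material
2 | ethoxyacetylene | CCOC#C | starting material
3 | 5-oxopent-4-enoyl chloride (ketene acid chloride) | O=C=CCCC(Cl)=O | intermediate
4 | 3-(2-ethoxy-4-oxocyclobut-2-en-1-yl)propanoyl chloride (racemic) | CCOC1=CC(=O)C1CCC(Cl)=O | intermediate
5 | 3-(2-ethoxy-4-oxocyclobut-2-en-1-yl)prop-1-en-1-one (racemic ketene) | CCOC1=CC(=O)C1CC=C=O | intermediate
6 | 4,4'-methylenebis(3-ethoxycyclobut-2-en-1-one), meso and racemic diastereomers | CCOC1=CC(=O)C1CC1C(=O)C=C1OCC | intermediate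
7 | N,N-diethylprop-2-yn-1-amine | CCN(CC)CC#C | starting material
8 | lithium 3-(diethylamino)prop-1-yn-1-ide | [Li+].[C-]#CCN(CC)CC | intermediate
9 | lithium 3-(diethylamino)prop-1-yn-1-olate | [Li+].[O-]C#CCN(CC)CC | intermediate
10 | N,N-diethyl-3-(triisopropylsilyloxy)prop-2-yn-1-amine | CCN(CC)CC#CO[Si](C(C)C)(C(C)C)C(C)C | intermediate
11 | 3,7-diethoxynona-1,3,6,8-tetraene-1,9-dione (alkene geometry as formed) | O=C=CC(OCC)=CCC=C(OCC)C=C=O | intermediate
12 | 4,4'-(1,5-diethoxypenta-1,4-diene-1,5-diyl)bis[2-(diethylaminomethyl)-3-(triisopropylsilyloxy)cyclobut-2-en-1-one] (stereoisomer mixture) | CCN(CC)CC1=C(O[Si](C(C)C)(C(C)C)C(C)C)C(C(OCC)=CCC=C(OCC)C2C(=O)C(CN(CC)CC)=C2O[Si](C(C)C)(C(C)C)C(C)C)C1=O | intermediate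
13 | 2,12-bis(diethylaminomethyl)-5,9-diethoxy-3,11-bis(triisopropylsilyloxy)trideca-1,3,5,8,10,12-hexaene-1,13-dione (the isomer with the ketene and vinyl ends cis on each siloxy alkene cyclises) | O=C=C(CN(CC)CC)C(O[Si](C(C)C)(C(C)C)C(C)C)=CC(OCC)=CCC=C(OCC)C=C(O[Si](C(C)C)(C(C)C)C(C)C)C(CN(CC)CC)=C=O | intermediate
14 | 6,6'-methylenebis[2-(diethylaminomethyl)-5-ethoxy-3-(triisopropylsilyloxy)cyclohexa-2,4-dien-1-one] (stereoisomer mixture) | O=C1C(CN(CC)CC)=C(O[Si](C(C)C)(C(C)C)C(C)C)C=C(OCC)C1CC1C(=O)C(CN(CC)CC)=C(O[Si](C(C)C)(C(C)C)C(C)C)C=C1OCC | intermediate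
15 | bis[3-(diethylaminomethyl)-6-ethoxy-2-hydroxy-4-(triisopropylsilyloxy)phenyl]methane | CCOc1cc(O[Si](C(C)C)(C(C)C)C(C)C)c(CN(CC)CC)c(O)c1Cc1c(O)c(CN(CC)CC)c(O[Si](C(C)C)(C(C)C)C(C)C)cc1OCC | intermediate
16 | 1,1'-{methylenebis[5-(diethylaminomethyl)-2-ethoxy-4-hydroxy-6-(triisopropylsilyloxy)-3,1-phenylene]}di(propan-1-one) | CCOc1c(C(=O)CC)c(O[Si](C(C)C)(C(C)C)C(C)C)c(CN(CC)CC)c(O)c1Cc1c(O)c(CN(CC)CC)c(O[Si](C(C)C)(C(C)C)C(C)C)c(C(=O)CC)c1OCC | intermediate
17 | 1,1'-{methylenebis[5-(diethylaminomethyl)-2,4,6-trihydroxy-3,1-phenylene]}di(propan-1-one) | CCC(=O)c1c(O)c(CN(CC)CC)c(O)c(Cc2c(O)c(CN(CC)CC)c(O)c(C(=O)CC)c2O)c1O | intermediate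
18 | flopropione, 1-(2,4,6-trihydroxyphenyl)propan-1-one | CCC(=O)c1c(O)cc(O)cc1O | starting material
19 | 3,5-dihydroxy-6,6-dimethyl-2-propanoylcyclohexa-2,4-dien-1-one (propionylfilicinic acid) | CCC(=O)C1=C(O)C=C(O)C(C)(C)C1=O | intermediate
20 | 2,2'-methylenebis(3,5-dihydroxy-6-methylidene-4-propanoylcyclohexa-2,4-dien-1-one) (bis(o-quinone methide), formed one ring at a time) | C=C1C(=O)C(CC2=C(O)C(C(=O)CC)=C(O)C(=C)C2=O)=C(O)C(C(=O)CC)=C1O | intermediate
21 | 4,4'-{methylenebis[(2,4,6-trihydroxy-5-propanoyl-3,1-phenylene)methylene]}bis(3,5-dihydroxy-6,6-dimethyl-2-propanoylcyclohexa-2,4-dien-1-one), one enol tautomer drawn | CCC(=O)C1=C(O)C(Cc2c(O)c(Cc3c(O)c(CC4=C(O)C(C)(C)C(=O)C(C(=O)CC)=C4O)c(O)c(C(=O)CC)c3O)c(O)c(C(=O)CC)c2O)=C(O)C(C)(C)C1=O | target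

Total step count: 7
Longest linear sequence: 5 steps (steps 1, 3, 4, 5, 7); steps 2 and 6 feed in.

Steps most likely to fail

Step 3. The donor-substituted vinylketene may add the siloxyalkyne too slowly, so that ketene dimerisation, acylation of the newly formed phenol or amine-triggered oligomerisation consumes it, or only one half of 6 may be converted. The fallback takes rings B and C from a ready-made phloroglucinol instead of building them. It sets out from flopropione 18, which is condensed with half an equivalent of formaldehyde (aq. CH2O, dilute NaOH, 0 °C) to 1,1'-[methylenebis(2,4,6-trihydroxy-3,1-phenylene)]di(propan-1-one) F1. A twofold Mannich reaction at the one remaining ring C–H of each ring (Et2NH, aq. CH2O, EtOH, rt) then gives the bis-Mannich base, and the fallback comes back to the route at 17.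

Step 1. The half-reacted ketene acid chloride 3 may close through its acyl chloride oxygen to a six-membered chloro enol lactone, or the ketenes may dimerise, before ethoxyacetylene adds. The fallback builds the two rings one at a time, so that no ketene ever faces an acyl chloride in the same molecule. It sets out from ethoxyacetylene 2 and uses glutaric anhydride as the carbon source.
- Glutaric anhydride is opened with allyl alcohol (DMAP, CH2Cl2) to 5-(allyloxy)-5-oxopentanoic acid F2.
- Oxalyl chloride converts this into allyl 5-chloro-5-oxopentanoate F3.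
- Et3N in Et2O generates the ketene allyl 5-oxopent-4-enoate F4 (not isolated), which adds 2 to give allyl 3-(2-ethoxy-4-oxocyclobut-2-en-1-yl)propanoate F5.
- Pd(PPh3)4 with PhSiH3 removes the allyl group under neutral conditions to give 3-(2-ethoxy-4-oxocyclobut-2-en-1-yl)propanoic acid F6.
- 1-Chloro-N,N,2-trimethylprop-1-en-1-amine converts the acid into the acid chloride.

The fallback comes back to the route at 4, which is carried through 5 to 6 with Et3N and 2 as in step 1.

Step 7. Loss of diethylamine may be slow enough to demand temperatures at which the liberated base induces retro-Michael cleavage and scrambling of the central bridge. The fallback changes the leaving group so that the quinone methide forms in the cold. It sets out from 17, which is heated with acetic anhydride to exchange the amine for acetate and acetylate the phenols, giving the octaacetate [methylenebis(2,4,6-triacetoxy-5-propanoyl-3,1-phenylene)]dimethanediyl diacetate F7. Treating F7 with 19 and K2CO3 in MeOH at 0 °C frees the phenoxides, which expel the benzylic acetate; the enolate of 19 adds to the resulting quinone methide and the remaining aryl acetates are methanolysed. The fallback comes back to the route at the target 21.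

Further compounds
F1 | step 3 | 1,1'-[methylenebis(2,4,6-trihydroxy-3,1-phenylene)]di(propan-1-one) | CCC(=O)c1c(O)cc(O)c(Cc2c(O)cc(O)c(C(=O)CC)c2O)c1O
F2 | step 1 | 5-(allyloxy)-5-oxopentanoic acid | C=CCOC(=O)CCCC(=O)O
F3 | step 1 | allyl 5-chloro-5-oxopentanoate | C=CCOC(=O)CCCC(Cl)=O
F4 | step 1 | allyl 5-oxopent-4-enoate (ketene, not isolated) | C=CCOC(=O)CCC=C=O
F5 | step 1 | allyl 3-(2-ethoxy-4-oxocyclobut-2-en-1-yl)propanoate (racemic) | C=CCOC(=O)CCC1C(=O)C=C1OCC
F6 | step 1 | 3-(2-ethoxy-4-oxocyclobut-2-en-1-yl)propanoic acid (racemic) | CCOC1=CC(=O)C1CCC(=O)O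
F7 | step 7 | [methylenebis(2,4,6-triacetoxy-5-propanoyl-3,1-phenylene)]dimethanediyl diacetate | CCC(=O)c1c(OC(C)=O)c(COC(C)=O)c(OC(C)=O)c(Cc2c(OC(C)=O)c(COC(C)=O)c(OC(C)=O)c(C(=O)CC)c2OC(C)=O)c1OC(C)=O
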